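**Strategy**

The molecule is disconnected between thiazole C2, the ring carbon flanked by S1 and N3, and the gem-dimethyl quaternary carbon. C2–H is the one ring position made strongly electrophilic by protonation of N3, and the quaternary carbon is a stabilised tertiary radical once it carries a carboxyl group. The key step is a decarboxylative photoredox Minisci alkylation: the N-hydroxyphthalimide ester of the complete side-chain acid (both carbinol stereocentres, E-alkene and carbamate in place) releases CO2, and the tertiary radical attacks C2–H of 4-[(Z)-hexa-2,5-dienyl]thiazole, creating the quaternary centre and uniting the two halves in one operation. The ester comes from an α-formyl isobutyrate by allylboration and cross-metathesis.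

Key step: step 11

Assumption: in step 7 the (S,S)-antipode of the diaminocyclohexane-naphthyl bisphosphine ligand is taken to give the (R)-diol, by analogy with 2-alkyl-2-vinyloxiranes; if the sense proves opposite, the (R,R)-ligand is used and nothing else changes.

**Route**

Step 1
Reactants: 1 methyl 2,2-dimethyl-3-oxopropanoate
Product: 3 (3R)-3-hydroxy-2,2-dimethylhex-5-enoic acid, via hydroxy methyl ester 2 (not isolated)
Conditions: (+)-Ipc2B(allyl) (salt-free, from (−)-α-pinene), Et2O, −100 → −78 °C; aq. NaOH, H2O2, 0 °C → rt; then NaOH, MeOH/H2O, 50 °C; HCl to pH 2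
Reagents that add atoms: (+)-B-allyldiisopinocampheylborane, C=CCB([C@H]1C[C@H]2C[C@@H]([C@@H]1C)C2(C)C)[C@H]1C[C@H]2C[C@@H]([C@@H]1C)C2(C)C; sodium hydroxide, [Na+].[OH-]
Why: Brown allylboration through a chair Zimmerman–Traxler transition state should deliver the allyl group to the Re face of the non-enolisable, pivaldehyde-like aldehyde and set C3 as (R), and saponification in the same pot lets the acid be separated from isopinocampheol by extraction.

Step 2
Reactants: 3 (3R)-3-hydroxy-2,2-dimethylhex-5-enoic acid
Product: 5 (3R)-3-[(tert-butyldimethylsilyl)oxy]-2,2-dimethylhex-5-enoic acid, via bis-silylated silyl ester 4 (not isolated)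
Conditions: TBSOTf (2.5 equiv), 2,6-lutidine, CH2Cl2, −78 → 0 °C; then AcOH/THF/H2O, rt
Reagents that add atoms: tert-butyldimethylsilyl trifluoromethanesulfonate, CC(C)(C)[Si](C)(C)OS(=O)(=O)C(F)(F)F
Why: Silyl ether protection of the secondary alcohol (the labile silyl ester formed alongside is hydrolysed selectively by mild aqueous acid) blocks β-lactone formation and O-acylation when the acid is activated in step 3.

Step 3
Reactants: 5 (3R)-3-[(tert-butyldimethylsilyl)oxy]-2,2-dimethylhex-5-enoic acid
Product: 6 1,3-dioxoisoindolin-2-yl (3R)-3-[(tert-butyldimethylsilyl)oxy]-2,2-dimethylhex-5-enoate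
Conditions: N-hydroxyphthalimide, DIC, DMAP (cat.), CH2Cl2, rt
Reagents that add atoms: N-hydroxyphthalimide, O=C1c2ccccc2C(=O)N1O
Why: Steglich-type carbodiimide esterification should give the N-(acyloxy)phthalimide redox-active ester, and the α-quaternary acid has no epimerisable centre.

Step 4
Reactants: 7 but-3-yn-1-amine
Product: 8 methyl but-3-yn-1-ylcarbamate
Conditions: ClCO2Me, Et3N, CH2Cl2, 0 °C → rt
Reagents that add atoms: methyl chloroformate, COC(=O)Cl
Why: Schotten–Baumann-type N-acylation of the primary amine installs the methyl carbamate of the target at the outset.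

Step 5
Reactants: 8 methyl but-3-yn-1-ylcarbamate
Product: 9 methyl (3-methylidenepent-4-en-1-yl)carbamate
Conditions: Grubbs II (5 mol%), ethylene (1 atm), CH2Cl2, 40 °C
Reagents that add atoms: ethylene, C=C
Why: Ethylene–alkyne cross enyne metathesis should convert the terminal alkyne into the 2-substituted 1,3-butadiene with all atoms of ethylene retained.

Step 6
Reactants: 9 methyl (3-methylidenepent-4-en-1-yl)carbamate
Product: 10 rac-methyl [2-(2-ethenyloxiran-2-yl)ethyl]carbamate
Conditions: mCPBA (1.0 equiv), CH2Cl2/aq. phosphate buffer (pH 8), 0 °C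
Reagents that add atoms: 3-chloroperoxybenzoic acid, OOC(=O)c1cccc(Cl)c1
Why: Prilezhaev epoxidation should favour the more electron-rich 1,1-disubstituted double bond of the diene over the monosubstituted one, and buffering protects the acid-labile vinyl epoxide.

Step 7
Reactants: 10 rac-methyl [2-(2-ethenyloxiran-2-yl)ethyl]carbamate
Product: 11 methyl [(3R)-3-hydroxy-3-(hydroxymethyl)pent-4-en-1-yl]carbamate
Conditions: Pd2(dba)3·CHCl3 (1 mol%), (1S,2S)-N,N'-bis[2-(diphenylphosphino)-1-naphthoyl]cyclohexane-1,2-diamine (3 mol%), Et3B (2 mol%), NaHCO3, CH2Cl2/H2O, rt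
Reagents that add atoms: water, O
Why: Pd-catalysed dynamic kinetic asymmetric allylic substitution of the vinyl epoxide, in which the π-allyl diastereomers interconvert rapidly and boron-templated delivery of hydrogencarbonate (regenerated after loss of CO2, so the net change is hydration) to the tertiary allyl terminus within the chiral ligand pocket should set the tertiary carbinol as (R).

Step 8
Reactants: 6 1,3-dioxoisoindolin-2-yl (3R)-3-[(tert-butyldimethylsilyl)oxy]-2,2-dimethylhex-5-enoate; 11 methyl [(3R)-3-hydroxy-3-(hydroxymethyl)pent-4-en-1-yl]carbamate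
Product: 12 1,3-dioxoisoindolin-2-yl (3R,5E,7R)-3-[(tert-butyldimethylsilyl)oxy]-7-hydroxy-7-(hydroxymethyl)-9-[(methoxycarbonyl)amino]-2,2-dimethylnon-5-enoate
Conditions: Hoveyda–Grubbs II (7.5 mol%), 11 (1.5 equiv), CH2Cl2, 40 °C
Reagents that add atoms: none
Why: Olefin cross-metathesis between the terminal alkene of 6 and the non-dimerising alkene of 11, which sits on a fully substituted carbinol carbon, should give the E-disubstituted alkene under steric and thermodynamic control without touching either stereocentre.

Step 9
Reactants: 13 pent-1-en-4-yne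
Product: 14 tributyl[(1Z)-penta-1,4-dien-1-yl]stannane
Conditions: Bu3SnH (1.1 equiv), ZrCl4 (20 mol%), toluene, 0 °C
Reagents that add atoms: tributyltin hydride, CCCC[SnH](CCCC)CCCC
Why: Lewis-acid-catalysed trans-hydrostannation of the terminal alkyne places tin on the terminal carbon by anti addition and should give the (Z)-alkenylstannane while the isolated alkene stays untouched.

Step 10
Reactants: 15 4-(chloromethyl)-1,3-thiazole hydrochloride; 14 tributyl[(1Z)-penta-1,4-dien-1-yl]stannane
Product: 16 4-[(2Z)-hexa-2,5-dien-1-yl]-1,3-thiazole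
Conditions: Pd2(dba)3 (2.5 mol%), P(2-furyl)3 (10 mol%), i-Pr2NEt (1.1 equiv), THF, 60 °C
Reagents that add atoms: none
Why: Stille sp3–sp2 coupling of the benzylic-type chloride with the alkenylstannane proceeds with retention of alkene geometry and should give the skipped (Z)-diene.

Step 11
Reactants: 12 1,3-dioxoisoindolin-2-yl (3R,5E,7R)-3-[(tert-butyldimethylsilyl)oxy]-7-hydroxy-7-(hydroxymethyl)-9-[(methoxycarbonyl)amino]-2,2-dimethylnon-5-enoate; 16 4-[(2Z)-hexa-2,5-dien-1-yl]-1,3-thiazole
Product: 17 methyl N-[(3R,4E,7R)-7-[(tert-butyldimethylsilyl)oxy]-8-{4-[(2Z)-hexa-2,5-dien-1-yl]-1,3-thiazol-2-yl}-3-hydroxy-3-(hydroxymethyl)-8-methylnon-4-en-1-yl]carbamate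
Conditions: 4CzIPN (2 mol%), TFA (2 equiv), 16 (1.5 equiv), degassed DMSO, blue LEDs (450 nm), rt
Reagents that add atoms: none
Why: Decarboxylative Minisci C–H alkylation run as a photoredox cycle: the excited photocatalyst reduces the N-acyloxyphthalimide of 12, N–O cleavage and loss of CO2 give the nucleophilic tertiary α,α-dimethyl radical, this adds to C2 of the N3-protonated thiazole, and deprotonation plus one-electron oxidation of the adduct by the oxidised photocatalyst restore the aromatic ring. The closest known reaction type is the visible-light Minisci alkylation of azoles and azines at the carbon next to nitrogen with tertiary alkyl redox-active esters. No ring is closed and no stereocentre is created, since the new quaternary carbon carries two methyl groups and the radical is never located on the neighbouring (R)-carbinol carbon or on the remote tertiary carbinol. The step needs site selectivity for C2 over C5 and chemoselectivity for the heteroarene over four C=C bonds: protonation makes C2, between S1 and N3, the only strongly electrophilic position for a nucleophilic radical, the unactivated alkenes are polarity-mismatched, and the only cyclisations open to the radical (4-exo or 5-endo onto the E-alkene) are kinetically disfavoured. The redox-neutral conditions without peroxide or persulfate should spare the doubly allylic C–H bonds of the skipped diene, the free diol and the carbamate, and TFA at room temperature should not cleave the hindered TBS ether.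

Step 12
Reactants: 17 methyl N-[(3R,4E,7R)-7-[(tert-butyldimethylsilyl)oxy]-8-{4-[(2Z)-hexa-2,5-dien-1-yl]-1,3-thiazol-2-yl}-3-hydroxy-3-(hydroxymethyl)-8-methylnon-4-en-1-yl]carbamate
Product: 18 methyl N-[(3R,4E,7R)-3,7-dihydroxy-8-{4-[(2Z)-hexa-2,5-dien-1-yl]-1,3-thiazol-2-yl}-3-(hydroxymethyl)-8-methylnon-4-en-1-yl]carbamate (CNP0212145.1)
Conditions: HF·pyridine, pyridine, THF, 0 °C → rt
Reagents that add atoms: none
Why: Fluoride-mediated desilylation buffered with pyridine should remove the TBS ether without ionising the tertiary allylic alcohol or affecting the carbamate, the thiazole and the alkenes.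

**Compound list**

1 | methyl 2,2-dimethyl-3-oxopropanoate | COC(=O)C(C)(C)C=O | starting material
2 | methyl (3R)-3-hydroxy-2,2-dimethylhex-5-enoate | COC(=O)C(C)(C)[C@H](O)CC=C | intermediate (not isolated)
3 | (3R)-3-hydroxy-2,2-dimethylhex-5-enoic acid | OC(=O)C(C)(C)[C@H](O)CC=C | intermediate
4 | tert-butyldimethylsilyl (3R)-3-[(tert-butyldimethylsilyl)oxy]-2,2-dimethylhex-5-enoate | CC(C)(C)[Si](C)(C)OC(=O)C(C)(C)[C@H](O[Si](C)(C)C(C)(C)C)CC=C | intermediate (not isolated)
5 | (3R)-3-[(tert-butyldimethylsilyl)oxy]-2,2-dimethylhex-5-enoic acid | OC(=O)C(C)(C)[C@H](O[Si](C)(C)C(C)(C)C)CC=C | intermediate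
6 | 1,3-dioxoisoindolin-2-yl (3R)-3-[(tert-butyldimethylsilyl)oxy]-2,2-dimethylhex-5-enoate | O=C1c2ccccc2C(=O)N1OC(=O)C(C)(C)[C@H](O[Si](C)(C)C(C)(C)C)CC=C | intermediate
7 | but-3-yn-1-amine | NCCC#C | starting material
8 | methyl but-3-yn-1-ylcarbamate | COC(=O)NCCC#C | intermediate
9 | methyl (3-methylidenepent-4-en-1-yl)carbamate | COC(=O)NCCC(=C)C=C | intermediate
10 | rac-methyl [2-(2-ethenyloxiran-2-yl)ethyl]carbamate | COC(=O)NCCC1(C=C)CO1 | intermediate
11 | methyl [(3R)-3-hydroxy-3-(hydroxymethyl)pent-4-en-1-yl]carbamate | C=C[C@@](O)(CO)CCNC(=O)OC | intermediate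
12 | 1,3-dioxoisoindolin-2-yl (3R,5E,7R)-3-[(tert-butyldimethylsilyl)oxy]-7-hydroxy-7-(hydroxymethyl)-9-[(methoxycarbonyl)amino]-2,2-dimethylnon-5-enoate | O=C1c2ccccc2C(=O)N1OC(=O)C(C)(C)[C@H](O[Si](C)(C)C(C)(C)C)C/C=C/[C@@](O)(CO)CCNC(=O)OC | intermediate
13 | pent-1-en-4-yne | C=CCC#C | starting material
14 | tributyl[(1Z)-penta-1,4-dien-1-yl]stannane | C=CC/C=C\[Sn](CCCC)(CCCC)CCCC | intermediate
15 | 4-(chloromethyl)-1,3-thiazole hydrochloride | ClCc1cscn1.Cl | starting material
16 | 4-[(2Z)-hexa-2,5-dien-1-yl]-1,3-thiazole | C=CC/C=C\Cc1cscn1 | intermediate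
17 | methyl N-[(3R,4E,7R)-7-[(tert-butyldimethylsilyl)oxy]-8-{4-[(2Z)-hexa-2,5-dien-1-yl]-1,3-thiazol-2-yl}-3-hydroxy-3-(hydroxymethyl)-8-methylnon-4-en-1-yl]carbamate | C=CC/C=C\Cc1csc(C(C)(C)[C@H](O[Si](C)(C)C(C)(C)C)C/C=C/[C@@](O)(CO)CCNC(=O)OC)n1 | intermediate
18 | methyl N-[(3R,4E,7R)-3,7-dihydroxy-8-{4-[(2Z)-hexa-2,5-dien-1-yl]-1,3-thiazol-2-yl}-3-(hydroxymethyl)-8-methylnon-4-en-1-yl]carbamate | C=CC/C=C\Cc1csc(C(C)(C)[C@H](O)C/C=C/[C@@](O)(CO)CCNC(=O)OC)n1 | target

**Step count**

Total steps: 12. Longest linear sequence: 7 (steps 4, 5, 6, 7, 8, 11, 12).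

**Steps most likely to fail**

Step 11. The thiazole is only weakly basic, so the hindered tertiary radical may be lost to reduction, disproportionation or hydrogen abstraction from the doubly allylic positions before it adds to C2. The fallback makes the same C2–C bond by a two-electron, metal-catalysed route in which the thiazole is the nucleophile, and sets out from 12 and 16. The diol of 12 is capped with TESOTf and 2,6-lutidine to give the bis(triethylsilyl) ether of the redox-active ester F1. Thiazole 16 is zincated at C2, its most acidic ring C–H, with TMPZnCl·LiCl in THF to give the thiazol-2-ylzinc chloride F2, used in excess to absorb the carbamate N–H. A nickel(II)/bipyridine-catalysed decarboxylative Negishi-type arylation of the tertiary ester F1 with F2 should then give the tris-silylated coupling product F3. HF·pyridine removes all three silyl groups and the sequence comes back to the route at 18.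

Step 7. The π-allyl palladium intermediate may be captured by the internal carbamate nitrogen in a six-membered ring closure, or the larger side chain may slow π–σ–π equilibration and erode enantioselectivity. The fallback sets the tertiary carbinol by a reagent-controlled epoxidation instead and sets out from alkyne 8. Branched-selective Pd-catalysed methoxycarbonylation (Pd(OAc)2, 2-pyridyldiphenylphosphine, MsOH, CO, MeOH) gives the 2-substituted acrylate F4. DIBAL-H at −78 °C reduces it to the 2-substituted allylic alcohol F5. Sharpless asymmetric epoxidation with L-(+)-diethyl tartrate, Ti(OiPr)4 and TBHP should give the (S)-epoxy alcohol F6. Excess dimethylsulfonium methylide (Me3S+ I−, n-BuLi, THF) then opens the epoxide at its CH2 and expels dimethyl sulfide, a one-carbon homologation to the vinyl carbinol that leaves the stereocentre untouched and comes back to the route at 11.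

Step 6. The peracid may attack the monosubstituted double bond or both, and the vinyl epoxide may open under the acidic by-product. The fallback replaces direct oxygen transfer by halohydrin formation and ring closure and sets out from diene 9. NBS in wet DMSO at 0 °C, with water opening the bromonium ion at the tertiary allylic carbon, should give the bromohydrin F7. K2CO3 in MeOH closes the epoxide and the sequence comes back to the route at 10.

**Further compounds**

F1 | step 11 | 1,3-dioxoisoindolin-2-yl (3R,5E,7R)-3-[(tert-butyldimethylsilyl)oxy]-9-[(methoxycarbonyl)amino]-2,2-dimethyl-7-[(triethylsilyl)oxy]-7-{[(triethylsilyl)oxy]methyl}non-5-enoate | O=C1c2ccccc2C(=O)N1OC(=O)C(C)(C)[C@H](O[Si](C)(C)C(C)(C)C)C/C=C/[C@@](O[Si](CC)(CC)CC)(CO[Si](CC)(CC)CC)CCNC(=O)OC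
F2 | step 11 | chlorido{4-[(2Z)-hexa-2,5-dien-1-yl]-1,3-thiazol-2-yl}zinc | C=CC/C=C\Cc1csc([Zn]Cl)n1
F3 | step 11 | methyl N-[(3R,4E,7R)-7-[(tert-butyldimethylsilyl)oxy]-8-{4-[(2Z)-hexa-2,5-dien-1-yl]-1,3-thiazol-2-yl}-8-methyl-3-[(triethylsilyl)oxy]-3-{[(triethylsilyl)oxy]methyl}non-4-en-1-yl]carbamate | C=CC/C=C\Cc1csc(C(C)(C)[C@H](O[Si](C)(C)C(C)(C)C)C/C=C/[C@@](O[Si](CC)(CC)CC)(CO[Si](CC)(CC)CC)CCNC(=O)OC)n1
F4 | step 7 | methyl 4-[(methoxycarbonyl)amino]-2-methylidenebutanoate | COC(=O)C(=C)CCNC(=O)OC
F5 | step 7 | methyl [3-(hydroxymethyl)but-3-en-1-yl]carbamate | OCC(=C)CCNC(=O)OC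
F6 | step 7 | methyl {2-[(2S)-2-(hydroxymethyl)oxiran-2-yl]ethyl}carbamate | OC[C@@]1(CCNC(=O)OC)CO1
F7 | step 6 | rac-methyl [3-(bromomethyl)-3-hydroxypent-4-en-1-yl]carbamate | OC(CBr)(C=C)CCNC(=O)OC
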